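I began without constants, so I counted turnovers; two earlier runs were all I had to count from.

| flask | starting material | partner | remark | time |
|---|---|---|---|---|
| south | 0.058 M (in portions, 4) | 0.095 M | run made earlier; portions every 5.0 min |  |
| north-east | 0.23 M (in portions, 4) | 0.095 M | run made earlier; portions every 5.0 min |  |
| Saturday's | 0.050 M (in portions, 4) | 0.0950 M | the portions of starting material follow each other after 5.0 min, the first at the start | 1.0 h |
| Monday's | 0.10 M (in portions, 4) | 0.0950 M | the portions of starting material follow each other after 5.0 min, the first at the start | 1.0 h |
| Tuesday's | 0.20 M (in portions, 4) | 0.0950 M | the portions of starting material follow each other after 5.0 min, the first at the start | 1.0 h |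

- south (time / min: first product / %): 10.0: 10.5; 20.0: 24.9; 30.0: 32.9; 40.0: 36.5
- north-east (time / min: first product / %): 3.00: 2.8; 8.00: 7.7; 20.0: 21.1; 40.0: 29.5

(each reading ± 0.3 percentage points)

- the numbers in the tables scatter with a standard deviation of 0.3 percentage points
- a reading or a percentage of first product counts all its forms, free or not
- the concentration of first product that is asked is that of its free form alone
- "hardly changes" means that all values lie within two and a half points (for a concentration: within two and a half percent of the largest)

1. [first product] (only what is free in solution) at the end for Saturday's, Monday's, Tuesday's, in this order
2. how the row runs (rises, then falls / rises all the way / hardly changes / falls, then rises / falls all the way)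

The north-east run had given 0.714 of its partner to first product at 40.0 min, and this number is what I carried: the partner turnover, the fraction of the charge read as first product multiplied by the charge over the partner.

Had the partner stopped the earlier runs? The south run stood at 0.223 at the same time, and both turnovers were below one, so neither run had used up its partner by this count. Yet the fractions read were close, 36.5% and 29.5%, although the charges differed by a factor of 3.97.

What stood beside the first product, then? In the north-east run the unread charge came to 1.71 of the partner charge, more than the unclaimed partner, 0.286. The readings count bound forms, so I supposed that leftover starting material held first product, and that the free form followed counted product over that leftover.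

What does that mean for the three new flasks? Taking the south fraction for Saturday's and Monday's flasks and the north-east fraction for Tuesday's, my count for 40.0 min came to 0.192 for Saturday's flask, 0.384 for Monday's and 0.621 for Tuesday's. On Tuesday's flask the partner is the limiting reagent, so that turnover has a ceiling of one. Counted product over unread charge was 0.575 by the south fraction and less, 0.418, by the north-east fraction, so I expected Tuesday's flask to stand below Monday's. The readings give no free concentration, so I committed to a shape and no numbers: up to Monday's, as my judgement, then down.

The forecast gave 0.014 M, 0.021 M and 0.024 M, a row that rises all the way. It started from the same binding, “I suppose that product is tied up by excess starting material”, but it parted from me on the shape.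

The flasks gave 0.00587 M, 0.00680 M and 0.00486 M: the row rises, then falls, turning at a charge over partner of 1.01.

    starting material + first product ⇌ idle adduct, settled at all times (K = 420 M⁻¹)
    partner + first product → double product (k = 0.00670 M⁻¹ s⁻¹)
    starting material + partner → first product (k = 0.00810 M⁻¹ s⁻¹)
    starting material ⇌ dormant form (K = 0.820, k = 8.80 × 10⁻⁴ s⁻¹)

Tuesday's turnover, 0.621 by my count for 40.0 min, stood at 0.736 after 1.00 h, with 22.2% of its partner left and free first product at 2.43% of the charge. Saturday's, 0.192 by the same count, stood at 0.206, with free first product at 11.7% of the charge. At that time on Saturday's flask, partner went into first product 1.1 times as fast as into double product. Double product stood there at 10.7% of the charge, against 1.01% on Tuesday's flask.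

(Readings and results were computed on assumed constants; noise was put on by code.)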